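The route rests on cutting ring A (C10, C1, C2, ketone C3, C4, C5) at C1–C2, the bond that links the ring-fusion methine C10, held between the quaternary carbons C5 and C9, to the carbon alpha to the C3 carbonyl. Forward, a fully substituted ring B cyclohexane carrying a formyl group on C10 and an acetonyl group on C5 undergoes a base-mediated aldol condensation that forms C1–C2, closes ring A as the C1=C2 enone and lets C10 settle in the trans-fused configuration by reversible enolisation. The enone then blocks C2 so that the acid side chain can be attached at C4, and the hydroquinone is unmasked last.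

Key step: step 11

Numbering and conventions: the decalin numbering of the target is used throughout (ring A: C10, C1, C2, C3, C4, C5; ring B: C5 to C10; C3 ketone; C4 carries the propanoic acid chain; C5 and C9 quaternary; C8 the methyl-bearing methine). Ar = 2,5-dimethoxy-3-methylphenyl. From 10 on, the C8 methyl is cis to the C9 arylmethyl group and trans to the C9 methyl; from 15 on, the C5 methyl is cis to the C9 methyl.

Assumption: the (S,R,R) phosphoramidite is taken to deliver methyl to the enone face that gives 8S, as it does for simple dialkylzinc additions to cyclohexenone; if the opposite sense is found, its enantiomer is used. Centres that are erased or equilibrated later are carried as epimer mixtures and left open in the SMILES.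

Step 1
Reactants: 1 4-methoxy-2-methylphenol
Product: 2 2-hydroxy-5-methoxy-3-methylbenzaldehyde
Conditions: MgCl2, Et3N, (CH2O)n, MeCN, reflux; then 1 M HCl
Reagents that add atoms: paraformaldehyde (formaldehyde), C=O
Why: Magnesium-phenoxide-directed ortho-formylation (Casnati–Skattebøl type) can only reach the single free ortho position of 1, since the other ortho carbon carries the methyl group and the para carbon the methoxy group.

Step 2
Reactants: 2 2-hydroxy-5-methoxy-3-methylbenzaldehyde
Product: 3 2,5-dimethoxy-3-methylbenzaldehyde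
Conditions: MeI, K2CO3, DMF, rt
Reagents that add atoms: iodomethane, CI
Why: Williamson etherification of the phenol, to which the aldehyde is inert, gives the hydroquinone dimethyl ether that is carried to the end.

Step 3
Reactants: 4 cyclohex-2-en-1-one; 3 2,5-dimethoxy-3-methylbenzaldehyde
Product: 6 (2S,3S)-2-[Ar(hydroxy)methyl]-3-methylcyclohexan-1-one (both carbinol epimers), via methylzinc enolate 5 (not isolated)
Conditions: Cu(OTf)2 (2 mol %), O,O'-(S)-(1,1'-binaphthalene-2,2'-diyl) N,N-bis[(R)-1-phenylethyl]phosphoramidite (4 mol %), Me2Zn, toluene, −30 °C; then 3, −30 → 0 °C; 1 M HCl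
Reagents that add atoms: dimethylzinc, C[Zn]C
Why: Copper–phosphoramidite-catalysed enantioselective conjugate addition of Me2Zn sets C8 (S) under ligand control and the zinc enolate is trapped regiospecifically at C9 by aldol addition to 3 (tandem conjugate addition–aldol), the C9 and carbinol configurations being irrelevant because both centres are erased in steps 4 and 5.

Step 4
Reactants: 6 (2S,3S)-2-[Ar(hydroxy)methyl]-3-methylcyclohexan-1-one
Product: 8 (2E,3S)-2-(Ar-methylidene)-3-methylcyclohexan-1-one, via methanesulfonate 7 (not isolated)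
Conditions: MsCl, Et3N, CH2Cl2, 0 °C; then DBU, 0 °C → rt
Reagents that add atoms: none
Why: Mesylation and E1cB elimination of the beta-sulfonyloxy ketone give the arylidene ketone, and because C8–H is not acidified by the cross-conjugated carbonyl the C8 configuration should survive.

Step 5
Reactants: 8 (2E,3S)-2-(Ar-methylidene)-3-methylcyclohexan-1-one
Product: 10 (2S,3S)-2-(ArCH2)-2,3-dimethylcyclohexan-1-one, via lithium enolate 9 (not isolated)
Conditions: Li (2.2 equiv), t-BuOH (1 equiv), NH3/THF, −78 °C; then MeI, −78 → −33 °C; H2O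
Reagents that add atoms: iodomethane, CI
Why: Dissolving-metal reductive alkylation gives the C9=C10 enolate regiospecifically from the aryl-conjugated enone, and MeI should attack C9 anti to the C8 methyl, which is pseudoaxial in the enolate to avoid allylic strain, so that the new C9 methyl is trans to the C8 methyl and the arylmethyl group cis to it.

Step 6
Reactants: 10 (2S,3S)-2-(ArCH2)-2,3-dimethylcyclohexan-1-one; 11 3-bromo-2-methoxyprop-1-ene
Product: 13 (2S,3S)-2-(ArCH2)-6-(2-methoxyprop-2-en-1-yl)-2,3-dimethylcyclohexan-1-one (both C5 epimers), via lithium enolate 12 (not isolated)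
Conditions: LiN(i-Pr)2, THF, −78 °C; then 11, −78 → 0 °C
Reagents that add atoms: none
Why: Kinetic enolate alkylation, in which the quaternary C9 leaves C5 as the only enolisable position and the reactive allylic bromide installs the acetonyl group as an enol ether that tolerates the bases and the organolithium of the next two steps.

Step 7
Reactants: 13 (2S,3S)-2-(ArCH2)-6-(2-methoxyprop-2-en-1-yl)-2,3-dimethylcyclohexan-1-one
Product: 15 (2S,3S,6S)-2-(ArCH2)-6-(2-methoxyprop-2-en-1-yl)-2,3,6-trimethylcyclohexan-1-one, via lithium enolate 14 (not isolated)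
Conditions: LiN(i-Pr)2, THF, 0 °C; then MeI, DMPU, −78 °C → rt
Reagents that add atoms: iodomethane, CI
Why: Second enolate alkylation creating the quaternary C5, in which MeI is expected to enter on the enolate face opposite the arylmethyl group of C9 (avoidance of a 1,3-diaxial contact), so that the C5 methyl ends up cis to the C9 methyl.

Step 8
Reactants: 15 (2S,3S,6S)-2-(ArCH2)-6-(2-methoxyprop-2-en-1-yl)-2,3,6-trimethylcyclohexan-1-one
Product: 17 1-[(1S,3S,4S)-3-(ArCH2)-1,3,4-trimethyl-2-methylidenecyclohexyl]propan-2-one, via beta-hydroxysilane 16 (not isolated)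
Conditions: Me3SiCH2Li, THF, −78 → 0 °C; then 1 M H2SO4, THF, 0 °C → rt
Reagents that add atoms: (trimethylsilyl)methyllithium, [Li]C[Si](C)(C)C; water, O
Why: Peterson olefination, in which the small and strongly nucleophilic organolithium adds to the non-enolisable doubly neopentylic ketone and acid then triggers anti elimination to the C10 methylene group and hydrolyses the enol ether to the methyl ketone, which was kept masked until now so that it could neither consume the organolithium nor close onto the C10 carbonyl.

Step 9
Reactants: 17 1-[(1S,3S,4S)-3-(ArCH2)-1,3,4-trimethyl-2-methylidenecyclohexyl]propan-2-one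
Product: 19 diol with CH2OH on C10 and CH2CH(OH)CH3 on C5 (epimers at C10 and at the carbinol), via bis-borane adduct 18 (not isolated)
Conditions: BH3·THF, THF, 0 °C → rt; then NaOH, H2O2, 0 °C → rt
Reagents that add atoms: hydrogen peroxide, OO
Why: Anti-Markovnikov hydroboration–oxidation of the 1,1-disubstituted alkene puts the hydroxyl on C1, while the concurrent reduction of the methyl ketone is harmless because step 10 reoxidises it and the C10 configuration is open because it is equilibrated in step 11.

Step 10
Reactants: 19 diol with CH2OH on C10 and CH2CH(OH)CH3 on C5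
Product: 20 (1S,2S,3S,6S)-2-(ArCH2)-2,3,6-trimethyl-6-(2-oxopropyl)cyclohexane-1-carbaldehyde (keto aldehyde; carried together with its C10 epimer)
Conditions: Dess–Martin periodinane, CH2Cl2, rt
Reagents that add atoms: none
Why: Dess–Martin oxidation converts both alcohols under neutral conditions, so the 1,5-keto aldehyde should be obtained without premature aldol reaction.

Step 11
Reactants: 20 (1S,2S,3S,6S)-2-(ArCH2)-2,3,6-trimethyl-6-(2-oxopropyl)cyclohexane-1-carbaldehyde (with its C10 epimer)
Product: 22 (4aS,5S,6S,8aS)-5-(ArCH2)-5,6,8a-trimethyl-4a,5,6,7,8,8a-hexahydronaphthalen-2(1H)-one (trans-fused C1=C2 en-3-one), via ketol 21 (not isolated)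
Conditions: NaOMe (0.5 equiv), MeOH, 65 °C, until the ratio of ring-fusion isomers no longer changes
Reagents that add atoms: none
Why: Methoxide reversibly forms the terminal (C2) enolate of the methyl ketone, which adds to the aldehyde carbon C1 to give the ketol, and E1cB loss of water then gives the conjugated C1=C2 enone; this is the intramolecular aldol condensation of a 1,5-keto aldehyde, the ring-closing half of a Robinson annulation. Ring A closes in the favoured 6-(enolendo)-exo-trig mode, and no other enolate–carbonyl pairing is productive, since the C4 enolate or the aldehyde enolate could only form four-membered rings. The one new stereocentre, C10, is under thermodynamic control: it is alpha to the aldehyde before closure and gamma to the enone afterwards (reversible dienolate formation), so both C10 epimers of 20 should funnel to one enone. The trans-fused isomer is expected to dominate because it keeps C1 and C4 equatorial on ring B, whereas the cis-fused isomer must place either C1 axial and syn to the axial C8 methyl or, after inversion of ring B, C4 and the arylmethyl group in a 1,3-diaxial relationship. The only selectivity the step needs is this ring-fusion preference, and it is secured by the ring B substitution (C5, C8, C9) installed beforehand, none of which can epimerise under the conditions.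

Step 12
Reactants: 22 trans-fused C1=C2 en-3-one; 23 allyl bromide
Product: 25 4-allyl enone (22 with prop-2-en-1-yl on C4; C4 epimers), via lithium dienolate 24 (not isolated)
Conditions: LiN(i-Pr)2, THF, −78 °C; then 23, DMPU, −78 → −20 °C
Reagents that add atoms: none
Why: Kinetic alpha'-deprotonation of the enone (C2 is sp2 and the gamma C10–H is hindered, so only C4 is enolised) gives the cross-conjugated dienolate, whose alkylation by the reactive allylic halide probably occurs anti to the axial C5 methyl, the C4 configuration being corrected in step 15.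

Step 13
Reactants: 25 4-allyl enone
Product: 27 diol with C3 hydroxyl and 3-hydroxypropyl on C4 (C1=C2 retained; C3 and C4 epimers), via bis-borabicyclononane adduct 26 (not isolated)
Conditions: 9-BBN (3 equiv), THF, 0 °C → rt; then NaOH, H2O2
Reagents that add atoms: hydrogen peroxide, OO
Why: Hydroboration–oxidation with 9-BBN converts the terminal alkene into the primary alcohol (anti-Markovnikov) and reduces the enone carbonyl in the 1,2 sense without touching the ring alkene, the redox level at C3 being irrelevant because step 14 restores the ketone.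

Step 14
Reactants: 27 diol with C3 hydroxyl and 3-hydroxypropyl on C4
Product: 28 enone acid (22 with 2-carboxyethyl on C4; C4 epimers)
Conditions: CrO3, H2SO4, acetone/H2O, 0 °C
Reagents that add atoms: water, O
Why: Chromic acid (Jones) oxidation takes the primary alcohol to the carboxylic acid and the allylic alcohol back to the enone in one operation, and the dimethoxyarene should tolerate brief exposure at 0 °C.

Step 15
Reactants: 28 enone acid
Product: 30 3-[(1S,4aR,5S,6S,8aR)-5-(ArCH2)-5,6,8a-trimethyl-2-oxodecahydronaphthalen-1-yl]propanoic acid, via C4-epimeric keto acid 29 (not isolated)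
Conditions: H2 (1 atm), 10% Pd/C, EtOAc, rt; filter; then NaOMe, MeOH, rt; 1 M HCl
Reagents that add atoms: none
Why: Heterogeneous hydrogenation saturates only the enone C1=C2 bond, and base then equilibrates C4 through the C3–C4 enolate so that the chain becomes equatorial and cis to the axial C5 methyl (no 1,3-diaxial contact with C10–H and C2–H), while C10 is no longer acidic.

Step 16
Reactants: 30 saturated keto acid dimethyl ether
Product: 31 3-[(1S,4aR,5S,6S,8aR)-5-[(5-methyl-3,6-dioxocyclohexa-1,4-dien-1-yl)methyl]-5,6,8a-trimethyl-2-oxodecahydronaphthalen-1-yl]propanoic acid (quinone)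
Conditions: (NH4)2Ce(NO3)6, MeCN/H2O, 0 °C
Reagents that add atoms: water, O
Why: Oxidative demethylation of the para-dimethoxyarene gives the para-quinone, and the ketone, the acid and the C4 centre should be unaffected by the brief acidic conditions.

Step 17
Reactants: 31 quinone
Product: 32 3-[(1S,4aR,5S,6S,8aR)-5-[(2,5-dihydroxy-3-methylphenyl)methyl]-5,6,8a-trimethyl-2-oxodecahydronaphthalen-1-yl]propanoic acid (target CNP0167047.1)
Conditions: Na2S2O4, THF/H2O, rt
Reagents that add atoms: none
Why: Dithionite reduction of the quinone to the hydroquinone under near-neutral conditions leaves the ketone and the acid untouched and delivers the target.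

Compound list
1 | 4-methoxy-2-methylphenol | COc1ccc(O)c(C)c1 | starting material
2 | 2-hydroxy-5-methoxy-3-methylbenzaldehyde | COc1cc(C)c(O)c(C=O)c1 | intermediate
3 | 2,5-dimethoxy-3-methylbenzaldehyde | COc1cc(C)c(OC)c(C=O)c1 | intermediate
4 | cyclohex-2-en-1-one | O=C1C=CCCC1 | starting material
5 | methylzinc (S)-3-methylcyclohex-1-en-1-olate | C[Zn]OC1=C[C@@H](C)CCC1 | intermediate
6 | (2S,3S)-2-[Ar(hydroxy)methyl]-3-methylcyclohexan-1-one, both carbinol epimers | COc1cc(C)c(OC)c(C(O)[C@H]2C(=O)CCC[C@@H]2C)c1 | intermediate
7 | methanesulfonate of 6 | COc1cc(C)c(OC)c(C(OS(C)(=O)=O)[C@H]2C(=O)CCC[C@@H]2C)c1 | intermediate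
8 | (2E,3S)-2-(Ar-methylidene)-3-methylcyclohexan-1-one | COc1cc(C)c(OC)c(/C=C2/C(=O)CCC[C@@H]2C)c1 | intermediate
9 | lithium (3S)-2-(ArCH2)-3-methylcyclohex-1-en-1-olate (C9=C10 enolate) | [Li]OC1=C(Cc2cc(OC)cc(C)c2OC)[C@@H](C)CCC1 | intermediate
10 | (2S,3S)-2-(ArCH2)-2,3-dimethylcyclohexan-1-one | Cc1cc(OC)cc(C[C@]2(C)C(=O)CCC[C@@H]2C)c1OC | intermediate
11 | 3-bromo-2-methoxyprop-1-ene | COC(=C)CBr | starting material
12 | lithium C5=C10 enolate of 10 | Cc1cc(OC)cc(C[C@]2(C)C(O[Li])=CCC[C@@H]2C)c1OC | intermediate
13 | (2S,3S)-2-(ArCH2)-6-(2-methoxyprop-2-en-1-yl)-2,3-dimethylcyclohexan-1-one, C5 epimers | Cc1cc(OC)cc(C[C@]2(C)C(=O)C(CC(=C)OC)CC[C@@H]2C)c1OC | intermediate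
14 | lithium C5=C10 enolate of 13 | Cc1cc(OC)cc(C[C@]2(C)C(O[Li])=C(CC(=C)OC)CC[C@@H]2C)c1OC | intermediate
15 | (2S,3S,6S)-2-(ArCH2)-6-(2-methoxyprop-2-en-1-yl)-2,3,6-trimethylcyclohexan-1-one | Cc1cc(OC)cc(C[C@]2(C)C(=O)[C@](C)(CC(=C)OC)CC[C@@H]2C)c1OC | intermediate
16 | beta-hydroxysilane: 15 with C10 as a tertiary carbinol carrying CH2SiMe3 (C10 epimers) | Cc1cc(OC)cc(C[C@]2(C)C(O)(C[Si](C)(C)C)[C@](C)(CC(=C)OC)CC[C@@H]2C)c1OC | intermediate
17 | 1-[(1S,3S,4S)-3-(ArCH2)-1,3,4-trimethyl-2-methylidenecyclohexyl]propan-2-one | Cc1cc(OC)cc(C[C@]2(C)C(=C)[C@](C)(CC(C)=O)CC[C@@H]2C)c1OC | intermediate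
18 | bis-borane adduct of 17 (BH2 on C1, O–BH2 on C3; epimers) | Cc1cc(OC)cc(C[C@]2(C)C(CB)[C@](C)(CC(C)OB)CC[C@@H]2C)c1OC | intermediate
19 | diol: CH2OH on C10, CH2CH(OH)CH3 on C5 (epimers at C10 and carbinol) | Cc1cc(OC)cc(C[C@]2(C)C(CO)[C@](C)(CC(C)O)CC[C@@H]2C)c1OC | intermediate
20 | (1S,2S,3S,6S)-2-(ArCH2)-2,3,6-trimethyl-6-(2-oxopropyl)cyclohexane-1-carbaldehyde (key-step precursor; accompanied by its C10 epimer) | Cc1cc(OC)cc(C[C@]2(C)[C@@H](C=O)[C@](C)(CC(C)=O)CC[C@@H]2C)c1OC | intermediate
21 | ketol: trans-fused 1-hydroxy-3-oxo decalin from aldol addition (C1 carbinol epimers) | Cc1cc(OC)cc(C[C@]2(C)[C@H]3C(O)CC(=O)C[C@]3(C)CC[C@@H]2C)c1OC | intermediate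
22 | (4aS,5S,6S,8aS)-5-(ArCH2)-5,6,8a-trimethyl-4a,5,6,7,8,8a-hexahydronaphthalen-2(1H)-one (trans-fused C1=C2 en-3-one; key-step product) | Cc1cc(OC)cc(C[C@]2(C)[C@H]3C=CC(=O)C[C@]3(C)CC[C@@H]2C)c1OC | intermediate
23 | allyl bromide (3-bromoprop-1-ene) | C=CCBr | starting material
24 | lithium C3=C4 dienolate of 22 | Cc1cc(OC)cc(C[C@]2(C)[C@H]3C=CC(O[Li])=C[C@]3(C)CC[C@@H]2C)c1OC | intermediate
25 | 4-allyl enone: 22 with prop-2-en-1-yl on C4 (C4 epimers) | Cc1cc(OC)cc(C[C@]2(C)[C@H]3C=CC(=O)C(CC=C)[C@]3(C)CC[C@@H]2C)c1OC | intermediate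
26 | adduct of 25 with two 9-borabicyclo[3.3.1]nonane units (B on terminal chain carbon, B–O on C3) | Cc1cc(OC)cc(C[C@]2(C)[C@H]3C=CC(OB4C5CCCC4CCC5)C(CCCB4C5CCCC4CCC5)[C@]3(C)CC[C@@H]2C)c1OC | intermediate
27 | diol: C3 hydroxyl, 3-hydroxypropyl on C4, C1=C2 retained (C3 and C4 epimers) | Cc1cc(OC)cc(C[C@]2(C)[C@H]3C=CC(O)C(CCCO)[C@]3(C)CC[C@@H]2C)c1OC | intermediate
28 | enone acid: 22 with 2-carboxyethyl on C4 (C4 epimers) | Cc1cc(OC)cc(C[C@]2(C)[C@H]3C=CC(=O)C(CCC(=O)O)[C@]3(C)CC[C@@H]2C)c1OC | intermediate
29 | saturated keto acid, C4 epimers | Cc1cc(OC)cc(C[C@]2(C)[C@H]3CCC(=O)C(CCC(=O)O)[C@]3(C)CC[C@@H]2C)c1OC | intermediate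
30 | 3-[(1S,4aR,5S,6S,8aR)-5-(ArCH2)-5,6,8a-trimethyl-2-oxodecahydronaphthalen-1-yl]propanoic acid | Cc1cc(OC)cc(C[C@]2(C)[C@H]3CCC(=O)[C@@H](CCC(=O)O)[C@]3(C)CC[C@@H]2C)c1OC | intermediate
31 | 3-[(1S,4aR,5S,6S,8aR)-5-[(5-methyl-3,6-dioxocyclohexa-1,4-dien-1-yl)methyl]-5,6,8a-trimethyl-2-oxodecahydronaphthalen-1-yl]propanoic acid | CC1=CC(=O)C=C(C[C@]2(C)[C@H]3CCC(=O)[C@@H](CCC(=O)O)[C@]3(C)CC[C@@H]2C)C1=O | intermediate
32 | 3-[(1S,4aR,5S,6S,8aR)-5-[(2,5-dihydroxy-3-methylphenyl)methyl]-5,6,8a-trimethyl-2-oxodecahydronaphthalen-1-yl]propanoic acid (CNP0167047.1) | Cc1cc(O)cc(C[C@]2(C)[C@H]3CCC(=O)[C@@H](CCC(=O)O)[C@]3(C)CC[C@@H]2C)c1O | target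

Total step count: 17. Longest linear sequence: 17 steps (1 to 32); 4, 11 and 23 are bought and enter directly.

Steps most likely to fail

Step 11. The convergence at C10 may be incomplete: both ring-fusion isomers carry one severe 1,3-diaxial contact (methyl/methyl in the trans isomer, ring CH2/arylmethyl in the cis isomer), so the equilibrium may leave a substantial share of cis-fused enone, and enolisation of the hindered aldehyde may be too slow for full funnelling. The fallback replaces thermodynamic control by a kinetically controlled two-stage closure. It sets out from 20, which is treated with L-proline in DMSO at rt (enamine-catalysed aldol addition) and stopped at ketol 21; the ring fusion is then fixed in the bond-forming event, through the chair-like transition state in which both reacting arms are equatorial on ring B. The isolated ketol is converted with MsCl/Et3N at 0 °C into the ketol methanesulfonate F1, which DBU eliminates to the enone without exposing it to alkoxide. The fallback comes back to the route at 22.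

Step 7. The facial selectivity of the C5 methylation may be poor, because the two C9 substituents differ only modestly in size as seen from C5. The fallback builds C5 under catalyst control and sets out from 10. Methylation of enolate 12 with MeI gives the 6-methyl ketone F2. LiN(SiMe3)2 converts it into the lithium enolate F3, which is O-acylated with allyl chloroformate to the allyl enol carbonate F4. Pd2(dba)3 with the matched enantiomer of 4-tert-butyl-2-[2-(diphenylphosphino)phenyl]-4,5-dihydrooxazole then effects decarboxylative asymmetric allylic alkylation to the 6-allyl-6-methyl ketone F5, the ligand rather than the substrate choosing the face. Me3SiCH2Li followed by acid, as in step 8, gives through the beta-hydroxysilane F6 the methylene allyl diene F7. Wacker oxidation (PdCl2, CuCl, O2, DMF/H2O) of the monosubstituted alkene alone then comes back to the route at 17.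

Step 8. Carbanion addition to the doubly neopentylic C10 carbonyl may be too slow, or the acid-triggered elimination may be diverted by capture of the tertiary C10 cation (by the neighbouring carbonyl oxygen or by a 1,2-shift). The fallback replaces addition–elimination by a metal-alkylidene olefination under non-acidic conditions. It sets out from 15, which is treated with Cp2Ti(μ-CH2)(μ-Cl)AlMe2 (THF, pyridine, −40 °C → rt); the oxophilic titanium methylidene reacts by [2+2] addition and cycloreversion to give the methylene enol ether F8. Brief hydrolysis with oxalic acid in wet THF unmasks the methyl ketone and comes back to the route at 17.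

Further compounds
F1 | step 11 | methanesulfonate of ketol 21 | Cc1cc(OC)cc(C[C@]2(C)[C@H]3C(OS(C)(=O)=O)CC(=O)C[C@]3(C)CC[C@@H]2C)c1OC
F2 | step 7 | (2S,3S)-2-(ArCH2)-2,3,6-trimethylcyclohexan-1-one, C5 epimers | Cc1cc(OC)cc(C[C@]2(C)C(=O)C(C)CC[C@@H]2C)c1OC
F3 | step 7 | lithium C5=C10 enolate of F2 | Cc1cc(OC)cc(C[C@]2(C)C(O[Li])=C(C)CC[C@@H]2C)c1OC
F4 | step 7 | allyl enol carbonate of F2 | Cc1cc(OC)cc(C[C@]2(C)C(OC(=O)OCC=C)=C(C)CC[C@@H]2C)c1OC
F5 | step 7 | (2S,3S,6S)-2-(ArCH2)-6-allyl-2,3,6-trimethylcyclohexan-1-one | Cc1cc(OC)cc(C[C@]2(C)C(=O)[C@](C)(CC=C)CC[C@@H]2C)c1OC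
F6 | step 7 | beta-hydroxysilane from F5 (C10 carbinol carrying CH2SiMe3; C10 epimers) | Cc1cc(OC)cc(C[C@]2(C)C(O)(C[Si](C)(C)C)[C@](C)(CC=C)CC[C@@H]2C)c1OC
F7 | step 7 | methylene allyl diene (C10 exocyclic methylene; C5 methyl and allyl) | Cc1cc(OC)cc(C[C@]2(C)C(=C)[C@](C)(CC=C)CC[C@@H]2C)c1OC
F8 | step 8 | methylene enol ether (C10 exocyclic methylene; C5 methyl and 2-methoxyallyl) | Cc1cc(OC)cc(C[C@]2(C)C(=C)[C@](C)(CC(=C)OC)CC[C@@H]2C)c1OC
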